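The pitfall here is to take the half-life of the incoming ligand as the time it has to act.

    incoming ligand → decomposed reagent (k1 = 0.0120 s⁻¹)
    complex with two exchanged + incoming ligand ⇌ leaving ligand + complex with three exchanged (K2 = 3.91, k2 = 0.125 M⁻¹ s⁻¹)
    complex with one exchanged + incoming ligand ⇌ leaving ligand + complex with two exchanged (K3 = 6.3, k3 = 0.680 M⁻¹ s⁻¹)
    starting complex + incoming ligand ⇌ leaving ligand + complex with one exchanged (K4 = 26, k4 = 2.43 M⁻¹ s⁻¹)

| setting | Saturday's | Monday's | Sunday's | Thursday's |
|---|---|---|---|---|
| starting complex | 0.097 M | 0.097 M | 0.097 M (fed, over 10.0 min) | 0.097 M |
| incoming ligand | 0.900 equiv | 0.900 equiv | 0.900 equiv | 0.900 equiv (fed, over 10.0 min) |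
| leaving ligand | 5.00 equiv | 5.00 equiv | 5.00 equiv | 5.00 equiv |
| time | 10 min |  | 10 min | 10 min |
| remark | a closed flask charged with all of it at once and left for 10 min | a single well-mixed tank run continuously and read at steady state, 10 min in it on average | a stirred flask in which starting complex is dosed at a steady rate over 10.0 min without added volume, worked up at 10 min | a stirred flask in which incoming ligand is dosed at a steady rate over 10.0 min without added volume, worked up at 10 min |

- order of the set-ups by the amount of complex with one exchanged at the outlet or at the end, in percent of the starting complex put in, highest first (Saturday's / Monday's / Sunday's / Thursday's)
- amount of complex with one exchanged at the outlet or at the end, in percent of the starting complex put in, Saturday's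
- amount of complex with one exchanged at the outlet or at the end, in percent of the starting complex put in, Monday's
- amount of complex with one exchanged at the outlet or at the end, in percent of the starting complex put in, Sunday's
- amount of complex with one exchanged at the outlet or at the end, in percent of the starting complex put in, Thursday's

- the stated concentrations are those of everything mixed, before any reaction; amounts are the same in each set-up
- the feed brings no volume worth counting
- run time (Saturday's): 10 min

Each forward exchange goes with free incoming ligand. Alone, that ligand decomposes with a half-life of 0.96 min, so Saturday's 10 min is 10.4 half-lives and seems to leave 0.0747% of its charge. Yet Saturday's starting complex takes up ligand with a forward half-life of 0.054 min, much shorter, so the first exchange can be reckoned as a pre-equilibrium, and in the scheme ligand held in a complex does not decompose.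

The reckoning therefore uses the buffer number, the equilibrium constant of the first exchange over the equivalents of leaving ligand, 5.20: equivalents of complex with one exchanged held per equivalent of free incoming ligand, with starting complex and leaving ligand at their charges. With the second exchange set aside as a simplification, 16.1% of the ligand pool is free, and the pool's half-life stretches to 5.97 min, which makes 1.16 decay units in the run. That simplification rests on free ligand, not on the size of the constant: at equilibrium, complex with two exchanged per complex with one exchanged is 6.3 times free incoming ligand over leaving ligand, which is 0.183 with that free share of the whole ligand charge.

Saturday's pool decays from the start, giving 23.6% of complex with one exchanged. Monday's tank gives 34.9%. Thursday's dosing gives 44.6%. In Sunday's the buffer grows with the dosed complex, so the exponent becomes 2.53 and the figure 6.04%. These figures take starting complex at full charge, which overstates the holding, but the order stands: Thursday's, Monday's, Saturday's, Sunday's.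

The forecast gives the same order, Thursday's > Monday's > Saturday's > Sunday's, with lower figures: 17% for Saturday's, 25% for Monday's, 5% for Sunday's and 29% for Thursday's, holding that "Dosing the ligand late keeps the most alive at the end".

The simulation gives Thursday's > Monday's > Saturday's > Sunday's: 16.3% for Saturday's, 25.2% for Monday's, 4.66% for Sunday's and 30.5% for Thursday's.

The reckoned order stands, with Thursday's reckoned 44.6% above its 30.5%. With standing amounts put in, Thursday's starting complex at 65.9% and leaving ligand at 108% of its charge bring the buffer number to 3.18, and free ligand at 10.8% of its charge then gives 30.9%. The neighbour of Thursday's charged with 2.20 equiv of incoming ligand ends with starting complex 39.2%, leaving ligand 116% and free ligand 11.9% of its charge, so its number is 1.77 and the reckoning gives 46.3%; that neighbour holds 45.8% of complex with one exchanged.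

The numbers of this flask are assumed; the flask was simulated.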